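## Retrosynthetic overview
1. Locants: ring C1 carries the side chain, C3 carries Br, C4 carries Cl and CH3; C7 is the carbinol carbon, C8 the CH2, C9/C10 the oxirane carbons. The oxirane is the last ring made: 15 ⇒ prenyl ketol 14 (reagent-controlled epoxidation) ⇒ crotyl ketol 12 (cross metathesis).
2. Key bond C7–C8: 12 ⇒ α-diazo ketone 9 + (S)-but-3-en-2-ol 10. Capture of the carbene by the alcohol turns the acyl carbon C7 into the nucleophilic end of an enediol mono-ether. This end bonds to the allyl terminus by a [3,3] shift with chirality transfer, which sets C7 and gives the free tertiary OH and the methyl ketone at once.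
3. 9 ⇒ its C1 epimer 7 (kinetic protonation). Direct BrCl addition can only place Br trans to the side chain, so C1 first steers C3/C4 and is then inverted under their control.
4. 7 ⇒ ethyl ketone 4 (diazo transfer) ⇒ cyclohexene 3 (trans-diaxial Markovnikov BrCl addition).
5. 3 ⇒ isoprene 1 + ethyl vinyl ketone 2. The carbocycle is formed first, by a catalytic enantioselective Diels–Alder reaction.

Assumption: compounds 1, 2, 10 (≥98% ee) and 13, both chiral catalysts and 4-acetamidobenzenesulfonyl azide are bought.

## Route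

Step 1
Reactants: 1 isoprene; 2 pent-1-en-3-one
Product: 3 (R)-1-(4-methylcyclohex-3-en-1-yl)propan-1-one
Conditions: (S)-3,3-diphenyl-1-(o-tolyl)tetrahydro-1H,3H-pyrrolo[1,2-c][1,3,2]oxazaborole (10 mol %), Tf2NH (8 mol %), CH2Cl2, −40 °C
Reagents that add atoms: none
Why: Catalytic enantioselective Diels–Alder reaction, in which the protonated oxazaborolidine binds the enone carbonyl and shields one face, isoprene adds para-selectively to the open face, and the (S)-catalyst gives (R)-C1, the sense it shows with acrylates and vinyl ketones.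

Step 2
Reactants: 3 (R)-1-(4-methylcyclohex-3-en-1-yl)propan-1-one
Product: 4 1-[(1R,3S,4S)-3-bromo-4-chloro-4-methylcyclohexyl]propan-1-one
Conditions: NBS (1.1 equiv), SOCl2 (0.6 equiv), Ph3PO (5 mol %), CH2Cl2, −40 to 0 °C
Reagents that add atoms: N-bromosuccinimide, O=C1CCC(=O)N1Br; thionyl chloride, O=S(Cl)Cl
Why: Lewis-base-catalysed anti bromochlorination (electrophilic addition), in which bromonium formation is reversible and chloride opens it at the tertiary carbon through the chair-like trans-diaxial (Fürst–Plattner) transition state with the propanoyl group equatorial, so Br ends at C3 trans and Cl at C4 cis to the side chain and (R)-C1 fixes (3S,4S) (expected dr about 6:1, minor isomer removed by chromatography).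

Step 3
Reactants: 4 1-[(1R,3S,4S)-3-bromo-4-chloro-4-methylcyclohexyl]propan-1-one
Product: 7 1-[(1R,3S,4S)-3-bromo-4-chloro-4-methylcyclohexyl]-2-diazopropan-1-one, via lithium enolate 5 (not isolated), via trifluoroacetyl diketone 6 (not isolated)
Conditions: LiN(SiMe3)2, THF, −78 °C; CF3CO2CH2CF3; aq HCl work-up; then 4-acetamidobenzenesulfonyl azide, Et3N, H2O (1 equiv), MeCN, 23 °C
Reagents that add atoms: 4-acetamidobenzenesulfonyl azide, CC(=O)Nc1ccc(cc1)S(=O)(=O)N=[N+]=[N-]; 2,2,2-trifluoroethyl trifluoroacetate, FC(F)(F)COC(=O)C(F)(F)F (its CF3CO group stays only in 6)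
Why: Detrifluoroacetylative (Regitz-type deacylative) diazo transfer, in which the hindered amide removes the CH2 proton rather than the tertiary C1–H, C-trifluoroacetylation activates that carbon for attack on the azide and is lost again, and no stereocenter is touched.

Step 4
Reactants: 7 1-[(1R,3S,4S)-3-bromo-4-chloro-4-methylcyclohexyl]-2-diazopropan-1-one
Product: 9 1-[(1S,3S,4S)-3-bromo-4-chloro-4-methylcyclohexyl]-2-diazopropan-1-one, via exocyclic lithium enolate 8 (not isolated)
Conditions: LiN(i-Pr)2 (1.1 equiv), THF, −78 °C, 15 min; cannulate into 2,6-di-tert-butyl-4-methylphenol (3 equiv), THF, −78 °C; water work-up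
Reagents that add atoms: none
Why: Zimmerman-type kinetic protonation of an exocyclic enolate, in which C1–H is the only acidic proton left, the ring of 8 keeps Br and Cl axial and CH3 equatorial, the axial C3–Br blocks the axial face of C1, and the bulky phenol therefore delivers the proton from the equatorial face and pushes the acyl group to the side of Br, which inverts C1 to (S) before the ring flips to the chair with side chain, Br and Cl equatorial.

Step 5 (key step)
Reactants: 9 1-[(1S,3S,4S)-3-bromo-4-chloro-4-methylcyclohexyl]-2-diazopropan-1-one; 10 (S)-but-3-en-2-ol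
Product: 12 (3S,5E)-3-[(1S,3S,4S)-3-bromo-4-chloro-4-methylcyclohexyl]-3-hydroxyhept-5-en-2-one, via (Z)-alkoxy enol 11 (not isolated)
Conditions: Rh2(OAc)4 (1 mol %), 10 (1.5 equiv), PhH, 80 °C, slow addition of 9
Reagents that add atoms: none
Why: Rhodium-carbenoid-initiated Claisen rearrangement, in which loss of N2 makes the normally nucleophilic α-carbon an electrophilic carbene (an enolonium-type centre) that is captured by the OH of 10, the internal proton shift gives the (Z)-2-alkoxy enol 11, a mono-ether of an enediol whose former acyl carbon C7 is nucleophilic like an acyl anion equivalent, and its chair [3,3] shift with the carbinol methyl equatorial bonds C7 to the allyl terminus C8 faster than ketonisation, so that the (S)-carbinol centre is traded for (S)-C7 and an (E)-alkene.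

Step 6
Reactants: 12 (3S,5E)-3-[(1S,3S,4S)-3-bromo-4-chloro-4-methylcyclohexyl]-3-hydroxyhept-5-en-2-one; 13 2-methylbut-2-ene
Product: 14 (3S)-3-[(1S,3S,4S)-3-bromo-4-chloro-4-methylcyclohexyl]-3-hydroxy-6-methylhept-5-en-2-one
Conditions: second-generation Grubbs catalyst (H2IMes)(PCy3)Cl2Ru=CHPh (5 mol %), 13 (excess, co-solvent), CH2Cl2, 40 °C
Reagents that add atoms: none
Why: Olefin cross metathesis, which exchanges the ethylidene end of the only alkene in 12 for isopropylidene, is driven by excess 13 and loss of volatile butene, gives a trisubstituted alkene that no longer reacts, and touches no stereocenter.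

Step 7
Reactants: 14 (3S)-3-[(1S,3S,4S)-3-bromo-4-chloro-4-methylcyclohexyl]-3-hydroxy-6-methylhept-5-en-2-one
Product: 15 (3S)-3-[(1S,3S,4S)-3-bromo-4-chloro-4-methylcyclohexyl]-4-[(2R)-3,3-dimethyloxiran-2-yl]-3-hydroxybutan-2-one
Conditions: 1,2:4,5-di-O-isopropylidene-β-D-erythro-2,3-hexodiulo-2,6-pyranose (Shi ketone from D-fructose, 30 mol %), KHSO5 (as 2KHSO5·KHSO4·K2SO4), K2CO3, Bu4NHSO4 (cat.), MeCN–(MeO)2CH2/aq Na2B4O7–Na2EDTA buffer, 0 °C
Reagents that add atoms: potassium peroxymonosulfate, [K+].[O-]S(=O)(=O)OO
Why: Shi asymmetric epoxidation, in which the chiral dioxirane meets the trisubstituted alkene in the spiro transition state and the D-fructose series gives the (R)-configured CH–O carbon C9 by reagent control (about 10:1, minor epimer removed by chromatography), while the equatorial halides and the tertiary ketol survive the cold carbonate buffer.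

## Compound list
1 | isoprene (2-methylbuta-1,3-diene) | CC(=C)C=C | starting material
2 | pent-1-en-3-one (ethyl vinyl ketone) | CCC(=O)C=C | starting material
3 | (R)-1-(4-methylcyclohex-3-en-1-yl)propan-1-one | CCC(=O)[C@@H]1CCC(C)=CC1 | intermediate
4 | 1-[(1R,3S,4S)-3-bromo-4-chloro-4-methylcyclohexyl]propan-1-one (Br and Cl trans-diaxial, acyl equatorial and trans to Br) | CCC(=O)[C@@H]1CC[C@](C)(Cl)[C@@H](Br)C1 | intermediate
5 | lithium enolate of 4 on the ethyl side (not isolated) | [Li+].CC=C([O-])[C@@H]1CC[C@](C)(Cl)[C@@H](Br)C1 | intermediate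
6 | 1-[(1R,3S,4S)-3-bromo-4-chloro-4-methylcyclohexyl]-4,4,4-trifluoro-2-methylbutane-1,3-dione (crude, not isolated) | CC(C(=O)C(F)(F)F)C(=O)[C@@H]1CC[C@](C)(Cl)[C@@H](Br)C1 | intermediate
7 | 1-[(1R,3S,4S)-3-bromo-4-chloro-4-methylcyclohexyl]-2-diazopropan-1-one | CC(=[N+]=[N-])C(=O)[C@@H]1CC[C@](C)(Cl)[C@@H](Br)C1 | intermediate
8 | lithium 1-[(3S,4S)-3-bromo-4-chloro-4-methylcyclohexylidene]-2-diazopropan-1-olate (not isolated) | [Li+].CC(=[N+]=[N-])C([O-])=C1CC[C@](C)(Cl)[C@@H](Br)C1 | intermediate
9 | 1-[(1S,3S,4S)-3-bromo-4-chloro-4-methylcyclohexyl]-2-diazopropan-1-one (acyl, Br and Cl equatorial, CH3 axial) | CC(=[N+]=[N-])C(=O)[C@H]1CC[C@](C)(Cl)[C@@H](Br)C1 | intermediate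
10 | (S)-but-3-en-2-ol | C[C@H](O)C=C | starting material
11 | (1Z)-1-[(1S,3S,4S)-3-bromo-4-chloro-4-methylcyclohexyl]-2-[(2S)-but-3-en-2-yloxy]prop-1-en-1-ol (not isolated) | O/C([C@H]1CC[C@](C)(Cl)[C@@H](Br)C1)=C(/C)O[C@@H](C)C=C | intermediate
12 | (3S,5E)-3-[(1S,3S,4S)-3-bromo-4-chloro-4-methylcyclohexyl]-3-hydroxyhept-5-en-2-one | CC(=O)[C@](O)(C/C=C/C)[C@H]1CC[C@](C)(Cl)[C@@H](Br)C1 | intermediate
13 | 2-methylbut-2-ene | CC=C(C)C | starting material
14 | (3S)-3-[(1S,3S,4S)-3-bromo-4-chloro-4-methylcyclohexyl]-3-hydroxy-6-methylhept-5-en-2-one | CC(=O)[C@](O)(CC=C(C)C)[C@H]1CC[C@](C)(Cl)[C@@H](Br)C1 | intermediate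
15 | (3S)-3-[(1S,3S,4S)-3-bromo-4-chloro-4-methylcyclohexyl]-4-[(2R)-3,3-dimethyloxiran-2-yl]-3-hydroxybutan-2-one (CNP0256797.1) | CC(=O)[C@](O)(C[C@H]1OC1(C)C)[C@H]1CC[C@](C)(Cl)[C@@H](Br)C1 | target

## Step count and risks
Total step count: 7. Longest linear sequence: 7 steps (1 + 2 → 15). Any minor enantiomer carried from step 1 becomes a diastereomer once enantiopure 10 is built in, and it is removed by chromatography at 12.

**Step 5.** Three things can go wrong:
- The carbene may undergo a 1,2-hydride shift to the vinyl ketone.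
- Enol 11 may ketonise before it rearranges.
- A boat transition state would erode the chirality transfer.

The fallback sets out from 9 and 10 and comes back at 12. The O–H insertion product is made on purpose with Rh2(O2CCF3)4 in CH2Cl2 at 23 °C. This gives 1-[(1S,3S,4S)-3-bromo-4-chloro-4-methylcyclohexyl]-2-[(2S)-but-3-en-2-yloxy]propan-1-one F2, whose epimers at the ether-bearing carbon do not matter. That carbon is then deprotonated with KN(SiMe3)2 in toluene at −78 °C. The product is the chelated potassium (1Z)-1-[(1S,3S,4S)-3-bromo-4-chloro-4-methylcyclohexyl]-2-[(2S)-but-3-en-2-yloxy]prop-1-en-1-olate F3. On warming to 0 °C its anionic oxy-Claisen rearrangement runs through the same chair, and an NH4Cl quench gives 12.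

**Step 4.** Enolate 8 could close a cyclopropane onto C3–Br or lose HX. The facial selectivity of the protonation may also be only moderate. The fallback sets out from 7 and comes back at 9. The two C1 epimers are equilibrated with DBU (0.2 equiv) in DMSO at 23 °C, where the polar medium favours the diequatorial dihalide. Compound 9 is separated by chromatography and recovered 7 is recycled. This makes no new compound (F0).

**Step 2.** The ketone could be brominated at its α-carbon, and the ratio of facial isomers may be lower than expected. The fallback sets out from 3 and comes back at 4. NBS in aqueous acetone at 0 °C gives the trans-diaxial bromohydrin 1-[(1R,3S,4S)-3-bromo-4-hydroxy-4-methylcyclohexyl]propan-1-one F1, which is easier to purify. Dry HCl in CH2Cl2 at 0 °C then replaces the tertiary OH by Cl with retention. The antiperiplanar Br reforms the same bromonium ion, and chloride opens it diaxially at C4.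

## Further compounds
F1 | step 2 | 1-[(1R,3S,4S)-3-bromo-4-hydroxy-4-methylcyclohexyl]propan-1-one | CCC(=O)[C@@H]1CC[C@](C)(O)[C@@H](Br)C1
F0 | step 4 | none | none
F2 | step 5 | 1-[(1S,3S,4S)-3-bromo-4-chloro-4-methylcyclohexyl]-2-[(2S)-but-3-en-2-yloxy]propan-1-one | CC(O[C@@H](C)C=C)C(=O)[C@H]1CC[C@](C)(Cl)[C@@H](Br)C1
F3 | step 5 | potassium (1Z)-1-[(1S,3S,4S)-3-bromo-4-chloro-4-methylcyclohexyl]-2-[(2S)-but-3-en-2-yloxy]prop-1-en-1-olate | [K+].[O-]/C([C@H]1CC[C@](C)(Cl)[C@@H](Br)C1)=C(/C)O[C@@H](C)C=C
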